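Conneotricone is disconnected at the diaryl ether C–O bond on ring A (the benzene ring bearing CH3, OH and CO2H). The ring A carbon that holds this ether oxygen sits between the carbon bearing CO2H and the carbon bearing the depsidone C=O, so the corresponding C–F is doubly ortho-activated. In the key step the C4 phenoxide of ring B (the phthalide benzene ring) of a depside displaces that fluoride, making the ether bond and the seven-membered ring at once. The precursor, fluoro depside 19, carries ring A as MOM ether and tert-butyl ester and ring B as an acetonide; both rings are built separately, esterified, cyclised and unmasked with acid.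

Key step: step 14

Remark: ring B is numbered as a phthalide (C1 lactone C=O, C3 lactone CH2, C4 ether oxygen, C5 ester oxygen, C6 CH2OH, C7 OH); the target has no stereocentre, so no configuration has to be set.

**Ring A acid (steps 1–3)**

Step 1
Reactants: 1 3-fluoro-5-methylphenol
Product: 2 1-fluoro-3-(methoxymethoxy)-5-methylbenzene
Conditions: MOMCl, iPr2NEt, CH2Cl2, 0 °C to rt
Reagents that add atoms: chloromethyl methyl ether, COCCl
Why: O-alkylation of the phenol by the reactive chloromethyl ether under amine base (Williamson-type acetal formation) should give the MOM ether, which serves later both as protecting group and as metalation director.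

Step 2
Reactants: 2 1-fluoro-3-(methoxymethoxy)-5-methylbenzene
Product: 4 tert-butyl 2-fluoro-6-(methoxymethoxy)-4-methylbenzoate, via aryllithium 3 (not isolated)
Conditions: n-BuLi, THF, −78 °C; then Boc2O (inverse addition), −78 to −20 °C
Reagents that add atoms: di-tert-butyl dicarbonate, CC(C)(C)OC(=O)OC(=O)OC(C)(C)C
Why: Directed ortho-metalation should remove the C–H between fluorine and the MOM ether, which is acidified by both neighbours and chelated by the acetal, at a temperature below LiF loss, and acylation of the aryllithium by Boc2O should stop at the hindered tert-butyl ester.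

Step 3
Reactants: 4 tert-butyl 2-fluoro-6-(methoxymethoxy)-4-methylbenzoate
Product: 6 3-(tert-butoxycarbonyl)-2-fluoro-4-(methoxymethoxy)-6-methylbenzoic acid, via aryllithium 5 (not isolated)
Conditions: LiTMP (from 2,2,6,6-tetramethylpiperidine and n-BuLi), THF, −78 °C; then CO2, −78 °C to rt; cold dilute HCl to pH 3
Reagents that add atoms: carbon dioxide, O=C=O
Why: Directed ortho-metalation with a hindered lithium amide is governed by acidity, so the only C–H ortho to fluorine (between F and CH3) should be removed in preference to the one beside the MOM ether, while the tert-butyl ester, shielded by two ortho groups and twisted out of conjugation, should neither be attacked nor acidify the para methyl group, and carboxylation of the aryllithium then gives the acid.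

**Ring B phenol (steps 4–11)**

Step 4
Reactants: 7 2,4,5-trimethoxybenzoic acid
Product: 8 4,5,7-trimethoxyphthalide
Conditions: Pd(OAc)2 (10 mol%), K2HPO4, CH2Br2, 140 °C, sealed tube
Reagents that add atoms: dibromomethane, BrCBr
Why: Carboxylate-directed ortho C–H activation by divalent palladium can occur only at the single free ortho position, and alkylation of the arylpalladium species by CH2Br2 followed by intramolecular SN2 attack of the carboxylate on the benzylic bromide should close the lactone (C–H alkylation/lactonisation of a benzoic acid).

Step 5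
Reactants: 8 4,5,7-trimethoxyphthalide
Product: 9 4,5,7-trihydroxyphthalide
Conditions: BBr3, CH2Cl2, −78 °C to rt, argon; MeOH then water; used crude
Reagents that add atoms: none
Why: Lewis-acid ether cleavage, in which BBr3 coordinates each aryl methyl ether and bromide removes the methyl group by SN2, should free all three phenols while the phthalide lactone stays intact at or below room temperature.

Step 6
Reactants: 9 4,5,7-trihydroxyphthalide
Product: 10 7-hydroxy-4,5-(diphenylmethylenedioxy)phthalide
Conditions: Ph2CCl2, Ph2O, 175 °C
Reagents that add atoms: dichlorodiphenylmethane, ClC(Cl)(c1ccccc1)c1ccccc1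
Why: Catechol ketalisation with a geminal dichloride can form a five-membered ring only across the vicinal C4 and C5 oxygens, so the isolated C7 phenol should be left free without any selectivity between phenols being required.

Step 7
Reactants: 10 7-hydroxy-4,5-(diphenylmethylenedioxy)phthalide
Product: 11 6-formyl-7-hydroxy-4,5-(diphenylmethylenedioxy)phthalide
Conditions: MgCl2, Et3N, (CH2O)n, MeCN, reflux
Reagents that add atoms: paraformaldehyde (formaldehyde source), C=O
Why: Magnesium phenoxide-directed ortho-formylation (Casnati–Skattebøl reaction) should deliver formaldehyde from the C7 phenoxide to C6, the only free ring position, and the hydroxymethyl intermediate is oxidised in the same pot by hydride transfer to a second formaldehyde.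

Step 8
Reactants: 11 6-formyl-7-hydroxy-4,5-(diphenylmethylenedioxy)phthalide
Product: 12 7-hydroxy-6-(hydroxymethyl)-4,5-(diphenylmethylenedioxy)phthalide
Conditions: NaBH4, THF–MeOH, 0 °C
Reagents that add atoms: none
Why: Chemoselective hydride reduction should convert the aryl aldehyde to the benzylic alcohol at 0 °C much faster than NaBH4 touches the phthalide lactone.

Step 9
Reactants: 12 7-hydroxy-6-(hydroxymethyl)-4,5-(diphenylmethylenedioxy)phthalide
Product: 13 4,5-(diphenylmethylenedioxy)phthalide 6-CH2O/7-O acetonide
Conditions: 2,2-dimethoxypropane, PPTS (cat.), acetone, rt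
Reagents that add atoms: 2,2-dimethoxypropane, COC(C)(C)OC
Why: Acid-catalysed transketalisation of the ortho-hydroxybenzyl alcohol should give the six-membered 1,3-benzodioxin, and because the C5 oxygen is still locked in the diphenyl ketal the acetonide can form only toward the C7 oxygen.

Step 10
Reactants: 13 4,5-(diphenylmethylenedioxy)phthalide 6-CH2O/7-O acetonide
Product: 14 4,5-dihydroxyphthalide 6-CH2O/7-O acetonide
Conditions: H2 (1 atm), Pd/C, THF–MeOH, rt; product kept under argon
Reagents that add atoms: none
Why: Hydrogenolysis of the doubly benzylic C–O bonds of the diphenylmethylene ketal on Pd/C should release the catechol under neutral conditions that leave the acetonide and the lactone untouched.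

Step 11
Reactants: 14 4,5-dihydroxyphthalide 6-CH2O/7-O acetonide
Product: 16 4-(benzyloxy)-5-hydroxyphthalide 6-CH2O/7-O acetonide, via disodium catecholate 15 (not isolated)
Conditions: NaH (2.2 equiv), degassed DMF, 0 °C; then BnBr (1.0 equiv), 0 °C to rt; dilute HCl
Reagents that add atoms: benzyl bromide, BrCc1ccccc1
Why: Williamson etherification of the catechol dianion should place the single benzyl group on the more basic C4 phenoxide (meta to the lactone carbonyl) and not on the C5 phenoxide, whose charge is delocalised into the para lactone carbonyl, as in the dianion mono-alkylation of 3,4-dihydroxybenzaldehyde.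

**Coupling, ring closure and unmasking (steps 12–15)**

Step 12
Reactants: 6 3-(tert-butoxycarbonyl)-2-fluoro-4-(methoxymethoxy)-6-methylbenzoic acid; 16 4-(benzyloxy)-5-hydroxyphthalide 6-CH2O/7-O acetonide
Product: 18 benzyl-protected fluoro depside, via acid chloride 17 (not isolated)
Conditions: 1-chloro-N,N,2-trimethylprop-1-en-1-amine, CH2Cl2, 0 °C to rt; then 16, Et3N, DMAP (cat.), 0 °C to rt
Reagents that add atoms: none
Why: DMAP-catalysed acylation of a phenol by an acid chloride should work here because the α-chloroenamine forms the chloride without liberating acid, which spares the MOM ether and tert-butyl ester, and the acyl chloride is far more electrophilic than the C–F carbon in a non-polar solvent, so the only free phenol of 16 is esterified.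

Step 13
Reactants: 18 benzyl-protected fluoro depside
Product: 19 fluoro depside with free ring B C4 phenol
Conditions: H2 (1 atm), Pd/C, EtOAc, rt; used at once
Reagents that add atoms: none
Why: Hydrogenolysis of the benzyl aryl ether on Pd/C is fast and neutral, so the phenol should be released without acid or base that could start acyl migration, and the aryl fluoride, MOM ether, tert-butyl ester, acetonide and lactone are not cleaved at balloon pressure.

Step 14
Reactants: 19 fluoro depside with free ring B C4 phenol
Product: 21 protected conneotricone (MOM ether, tert-butyl ester, acetonide), via caesium phenoxide 20 (not isolated)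
Conditions: Cs2CO3 (1.5 equiv), DMF (0.005 M), rt to 40 °C
Reagents that add atoms: none
Why: Cs2CO3 deprotonates the ring B C4 phenol, and the phenoxide adds to the fluorine-bearing carbon of ring A to give a Meisenheimer anion whose charge is shared by the two flanking ester carbonyls (tert-butyl ester and depside carbonyl) before fluoride leaves and aromaticity returns (SNAr addition–elimination). The closest known reaction type is the intramolecular SNAr synthesis of diaryl ethers from phenols and ortho-carbonyl-activated aryl fluorides. The seven-membered dioxepinone ring closes through the existing ester tether by attack on a trigonal aromatic carbon, formally 7-exo-trig with respect to the ring A π-bond that carries the charge toward the tert-butyl ester. No stereocentre is formed. The step needs chemoselectivity for the C–F carbon over the depside carbonyl (1,2-acyl shift to the adjacent oxygen) and over intermolecular substitution; the first should be secured by the double ortho activation of the fluoride, by an acyl carbon shielded by its F and CH3 ortho neighbours and by the higher nucleophilicity of a phenoxide meta to the lactone carbonyl, the second by high dilution. Copper-mediated coupling is avoided because the ether is tetra-ortho-substituted, whereas here the crowded carbon is the most electrophilic site in the molecule and electron-rich ring B only has to act as nucleophile.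

Step 15
Reactants: 21 protected conneotricone (MOM ether, tert-butyl ester, acetonide)
Product: 22 conneotricone
Conditions: TFA–CH2Cl2–H2O (10:10:1), 0 °C to rt
Reagents that add atoms: none
Why: Acidolysis should ionise the MOM acetal and the acetonide through oxocarbenium ions that water captures and cleave the tert-butyl ester by loss of the tert-butyl cation, whereas the aryl ester of the depsidone and the phthalide lactone are stable to acid.

**Compound list**

1 | 3-fluoro-5-methylphenol | Cc1cc(O)cc(F)c1 | starting material
2 | 1-fluoro-3-(methoxymethoxy)-5-methylbenzene | COCOc1cc(C)cc(F)c1 | intermediate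
3 | 2-fluoro-6-(methoxymethoxy)-4-methylphenyllithium (not isolated) | [Li]c1c(F)cc(C)cc1OCOC | intermediate
4 | tert-butyl 2-fluoro-6-(methoxymethoxy)-4-methylbenzoate | Cc1cc(F)c(C(=O)OC(C)(C)C)c(OCOC)c1 | intermediate
5 | tert-butyl 2-fluoro-3-lithio-6-(methoxymethoxy)-4-methylbenzoate (not isolated) | Cc1cc(OCOC)c(C(=O)OC(C)(C)C)c(F)c1[Li] | intermediate
6 | 3-(tert-butoxycarbonyl)-2-fluoro-4-(methoxymethoxy)-6-methylbenzoic acid | Cc1cc(OCOC)c(C(=O)OC(C)(C)C)c(F)c1C(=O)O | intermediate
7 | 2,4,5-trimethoxybenzoic acid | COc1cc(OC)c(cc1OC)C(=O)O | starting material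
8 | 4,5,7-trimethoxyphthalide (4,5,7-trimethoxy-2-benzofuran-1(3H)-one) | COc1cc(OC)c2c(c1OC)COC2=O | intermediate
9 | 4,5,7-trihydroxyphthalide | Oc1cc(O)c2c(c1O)COC2=O | intermediate
10 | 7-hydroxy-4,5-(diphenylmethylenedioxy)phthalide (C4 and C5 oxygens bridged by CPh2) | Oc1cc2OC(c3ccccc3)(c3ccccc3)Oc2c2COC(=O)c12 | intermediate
11 | 6-formyl-7-hydroxy-4,5-(diphenylmethylenedioxy)phthalide | O=Cc1c(O)c2C(=O)OCc2c2OC(c3ccccc3)(c3ccccc3)Oc12 | intermediate
12 | 7-hydroxy-6-(hydroxymethyl)-4,5-(diphenylmethylenedioxy)phthalide | OCc1c(O)c2C(=O)OCc2c2OC(c3ccccc3)(c3ccccc3)Oc12 | intermediate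
13 | 4,5-(diphenylmethylenedioxy)phthalide with C6 CH2O and C7 O joined as isopropylidene acetal (2,2-dimethyl-4H-1,3-benzodioxin) | CC1(C)OCc2c(O1)c1C(=O)OCc1c1OC(c3ccccc3)(c3ccccc3)Oc12 | intermediate
14 | 4,5-dihydroxyphthalide 6-CH2O/7-O acetonide (ring B catechol) | CC1(C)OCc2c(O1)c1C(=O)OCc1c(O)c2O | intermediate
15 | disodium catecholate of 14 (not isolated) | CC1(C)OCc2c(O1)c1C(=O)OCc1c([O-])c2[O-].[Na+].[Na+] | intermediate
16 | 4-(benzyloxy)-5-hydroxyphthalide 6-CH2O/7-O acetonide | CC1(C)OCc2c(O1)c1C(=O)OCc1c(OCc1ccccc1)c2O | intermediate
17 | tert-butyl 3-(chlorocarbonyl)-2-fluoro-6-(methoxymethoxy)-4-methylbenzoate (not isolated) | Cc1cc(OCOC)c(C(=O)OC(C)(C)C)c(F)c1C(=O)Cl | intermediate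
18 | benzyl-protected fluoro depside: ring A acid 6 esterified to the C5 oxygen of 16 | Cc1cc(OCOC)c(C(=O)OC(C)(C)C)c(F)c1C(=O)Oc1c(OCc2ccccc2)c2COC(=O)c2c2OC(C)(C)OCc12 | intermediate
19 | fluoro depside with free ring B C4 phenol | Cc1cc(OCOC)c(C(=O)OC(C)(C)C)c(F)c1C(=O)Oc1c(O)c2COC(=O)c2c2OC(C)(C)OCc12 | intermediate
20 | caesium C4 phenoxide of 19 (not isolated) | Cc1cc(OCOC)c(C(=O)OC(C)(C)C)c(F)c1C(=O)Oc1c([O-])c2COC(=O)c2c2OC(C)(C)OCc12.[Cs+] | intermediate
21 | protected conneotricone (MOM ether, tert-butyl ester, acetonide) | Cc1cc(OCOC)c(C(=O)OC(C)(C)C)c2c1C(=O)Oc1c3COC(C)(C)Oc3c3C(=O)OCc3c1O2 | intermediate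
22 | conneotricone | Cc1cc(O)c(C(=O)O)c2c1C(=O)Oc1c(CO)c(O)c3c(c1O2)COC3=O | target

**Step count and risks**

Total step count: 15. Longest linear sequence: 12 steps (7 through steps 4–11, then steps 12–15).

Steps most likely to fail:

1. Step 14 (key step). The phenoxide may shift the acyl group to the adjacent oxygen before ring closure, which would lead to the reversed ring B orientation, or may react intermolecularly to give oligomers. The fallback forms the diaryl ether first and closes the lactone last; it sets out from 6 and 14 and returns at 21. Acid 6 is benzylated at the carboxyl group (BnBr, K2CO3, DMF) to benzyl tert-butyl 2-fluoro-4-(methoxymethoxy)-6-methylisophthalate F1. Catechol 14 is benzylated with one equivalent of BnBr and NaHCO3 in DMF, weak-base conditions that select the more acidic C5 phenol para to the lactone carbonyl, to give the C5 benzyl ether F2. K2CO3 in DMF then joins the C4 phenoxide of F2 to the same doubly activated fluoride of F1 by intermolecular SNAr, giving diaryl ether F3. Hydrogenolysis (H2, Pd/C) removes both benzyl groups to give hydroxy acid F4, and lactonisation with 2-chloro-1-methylpyridinium iodide and Et3N under dilution gives 21.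

2. Step 4. The electron-rich ortho-methoxy acid may undergo protodecarboxylation, or C–H palladation may stall at 140 °C. The fallback is amide-directed ortho-lithiation; it sets out from 7 and returns at 8. SOCl2 followed by Et2NH gives N,N-diethyl-2,4,5-trimethoxybenzamide F5. s-BuLi/TMEDA in THF at −78 °C lithiates the position between the amide and the C5 methoxy group, and DMF gives N,N-diethyl-2-formyl-3,4,6-trimethoxybenzamide F6. NaBH4 in MeOH gives N,N-diethyl-2-(hydroxymethyl)-3,4,6-trimethoxybenzamide F7, which lactonises on heating with TsOH in toluene, expelling diethylamine, to give 8.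

3. Step 3. Deprotonation may be incomplete or misdirected (toward the position beside the MOM ether or the benzylic methyl group), or the ortho-fluoro aryllithium may lose LiF on warming. The fallback installs the carboxyl carbon through a bromide; it sets out from 1 and returns at 6. Para-bromination with Bu4NBr3 in CH2Cl2–MeOH gives 4-bromo-3-fluoro-5-methylphenol F8, and MOMCl/iPr2NEt gives 2-bromo-1-fluoro-5-(methoxymethoxy)-3-methylbenzene F9. LiN(iPr)2 at −78 °C deprotonates between F and the MOM ether, and Boc2O gives tert-butyl 3-bromo-2-fluoro-6-(methoxymethoxy)-4-methylbenzoate F10. Bromine–magnesium exchange with iPrMgCl·LiCl in THF at −15 °C followed by CO2 gives 6.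

Further compounds
F1 | step 14 | benzyl tert-butyl 2-fluoro-4-(methoxymethoxy)-6-methylisophthalate | Cc1cc(OCOC)c(C(=O)OC(C)(C)C)c(F)c1C(=O)OCc1ccccc1
F2 | step 14 | 5-(benzyloxy)-4-hydroxyphthalide 6-CH2O/7-O acetonide | CC1(C)OCc2c(O1)c1C(=O)OCc1c(O)c2OCc1ccccc1
F3 | step 14 | diaryl ether of F1 and F2 (ring A C2–O–C4 ring B), benzyl ester and benzyl ether intact | Cc1cc(OCOC)c(C(=O)OC(C)(C)C)c(Oc2c(OCc3ccccc3)c3COC(C)(C)Oc3c3C(=O)OCc23)c1C(=O)OCc1ccccc1
F4 | step 14 | diaryl ether hydroxy acid (free ring A CO2H, free ring B C5 OH) | Cc1cc(OCOC)c(C(=O)OC(C)(C)C)c(Oc2c(O)c3COC(C)(C)Oc3c3C(=O)OCc23)c1C(=O)O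
F5 | step 4 | N,N-diethyl-2,4,5-trimethoxybenzamide | CCN(CC)C(=O)c1cc(OC)c(OC)cc1OC
F6 | step 4 | N,N-diethyl-2-formyl-3,4,6-trimethoxybenzamide | CCN(CC)C(=O)c1c(OC)cc(OC)c(OC)c1C=O
F7 | step 4 | N,N-diethyl-2-(hydroxymethyl)-3,4,6-trimethoxybenzamide | CCN(CC)C(=O)c1c(OC)cc(OC)c(OC)c1CO
F8 | step 3 | 4-bromo-3-fluoro-5-methylphenol | Cc1cc(O)cc(F)c1Br
F9 | step 3 | 2-bromo-1-fluoro-5-(methoxymethoxy)-3-methylbenzene | COCOc1cc(C)c(Br)c(F)c1
F10 | step 3 | tert-butyl 3-bromo-2-fluoro-6-(methoxymethoxy)-4-methylbenzoate | Cc1cc(OCOC)c(C(=O)OC(C)(C)C)c(F)c1Br
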